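The runs are simulated for substances that don't exist.

A flask charged with 0.400 M of starting material cannot make 0.555 M of target, yet the grey run read that much at 6.1 min.

| flask | starting material | reagent | target | time |
|---|---|---|---|---|
| blue | 0.400 M | 1.00 M |  |  |
| grey | 0.400 M | 1.00 M | 0.200 M |  |
| green | 1.60 M | 4.00 M |  | 6.1 min |

- blue run (time / min: [target] / M): 0.76: 0.006; 1.5: 0.040; 2.3: 0.082; 3.0: 0.131; 3.8: 0.181; 4.6: 0.228; 5.3: 0.261; 6.1: 0.289
- grey run (time / min: [target] / M): 0.76: 0.277; 1.5: 0.343; 2.3: 0.419; 3.0: 0.461; 3.8: 0.493; 4.6: 0.518; 5.3: 0.538; 6.1: 0.555

(standard deviation of a reading: 0.003 M)

- Overall: starting material + reagent -> target.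
- Constant volume, constant temperature.
- The analysis sees a species whether free or bound.
- "The second partner" is reagent.

* target in the green run at 6.1 min, as a share of the starting material charged

The contradiction went when I wrote the balance of the starting material, the limiting reagent, since the grey run charged less of it than of reagent. That run was seeded with 0.200 M of target, so it had made 0.355 M, which fits inside its charge. At that time the grey run had 11.2% outstanding, the outstanding share being the part of the charged starting material that has not yet appeared as new target, in whatever form it stands.

The blue run, unseeded, had 27.8% outstanding at the same time. By 0.76 min the blue run had made 0.006 M of target and the grey run 0.0770 M, so added target speeds the formation of target. I took the grey share as my yardstick for the green run, which is unseeded but charged at 4.00 times the blue concentrations.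

The forecast gave 99%, with a range of 90% to 100%, on these grounds: “Quadrupling all concentrations speeds the clock about eightfold”. That leaves 1.00% outstanding.

The green run gave 88.2%, and the scheme behind the readings was this:

    starting material + reagent → intermediate (2.106 M⁻¹ min⁻¹)
    intermediate → target (0.3108 min⁻¹)
    starting material + reagent ⇌ idle substrate-reagent adduct, settled at all times (4.790 M⁻¹)
    starting material + reagent + target → 2 target (7.320 M⁻² min⁻¹)

The forecast's number is what the blue run gives with its clock scaled as if first order in everything but starting material. The green outstanding share was 11.8%, which counts free starting material, idle substrate-reagent adduct and intermediate together. On the green charge of 1.60 M, the grey share of 11.2% comes to 0.179 M, give or take the 0.0120 M that the scatter of its one reading carries on that charge, and the green run had 0.189 M outstanding at 6.1 min.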